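The flask is charged with less solid reagent, 0.600 M, than substrate, 2.00 M of the two mirror images together, so I begin with the balance of this limiting reagent.

| setting | noon | flask |
|---|---|---|
| left-handed substrate | 1 M | 1.0 M |
| right-handed substrate | 1 M | 1.0 M |
| solid reagent | 0.90 M | 0.600 M |
| precatalyst | 50 mM | 50 mM |
| remark | run made earlier |  |
| time |  | 25 h |

noon run (percent of the left-handed substrate and right-handed substrate together charged)

| time / h | left-handed substrate / % | right-handed substrate / % | left-handed product / % |
|---|---|---|---|
| 1.00 | 51 | 45 | 2 |
| 2.50 | 46 | 47 | 5 |
| 5.00 | 34 | 49 | 16 |
| 8.00 | 22 | 48 | 26 |

(scatter of a reading: 2 percentage points)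

- free catalyst is single-handed; left-handed substrate and right-handed substrate are mirror images of each other, charged as a racemate, each of them at the stated concentration
- as a solid, counted per litre of solution: solid reagent
- the earlier runs were read with a standard deviation of 2 percentage points
- what may be going on: partner + catalyst intermediate A -> free catalyst + left-handed product; free catalyst + right-handed substrate <-> catalyst intermediate B; precatalyst -> free catalyst; solid reagent <-> partner; partner + catalyst intermediate B -> free catalyst + right-handed product; free catalyst + left-handed substrate <-> catalyst intermediate A
- at the start none of the solid reagent is in solution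
- an excess is below zero if the other one leads

* part of the left-handed substrate and right-handed substrate charged together that has reacted at 25 h
* excess of left-handed product over right-handed product in the product at 25 h
* excess of right-handed substrate over left-handed substrate among what is left of the two at 25 h

Each product takes up one partner, and each partner comes from the solid reagent, so in this flask the solid left, the partner in solution and the products made add up to the charge, and I expect the products to stop at the reagent ceiling, the solid reagent charged divided by the two substrates charged, 30.0 %. If this flask keeps the pace of left-handed product read from the scattered noon run between 2.50 h and 8.00 h, my estimate is that it needs about 7.86 h of such steady running to cover that ceiling, which is shorter than the 25 h allowed, so I commit to a flask standing near its ceiling at the asked time.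

The forecast gives 30.5 % reacted, a product excess of 90 % and a substrate excess of 38 %, on the ground that by then “the reaction has stopped, reagent-limited”.

The flask gives 31.0 % reacted, a product excess of 90.0 % and a substrate excess of 39.4 %.

    partner + catalyst intermediate A → free catalyst + left-handed product (k = 0.00210 M⁻¹ s⁻¹)
    free catalyst + right-handed substrate ⇌ catalyst intermediate B (K = 0.390 M⁻¹, k = 0.0130 M⁻¹ s⁻¹)
    precatalyst → free catalyst (k = 1.40 × 10⁻⁴ s⁻¹)
    solid reagent ⇌ partner, rate k4*(cs4 - [partner]) while solid is left; crystals form when [partner] > cs4 (solubility = 0.480 M, k = 7.50 × 10⁻⁴ s⁻¹)
    partner + catalyst intermediate B → free catalyst + right-handed product (k = 4.20 × 10⁻⁴ M⁻¹ s⁻¹)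
    free catalyst + left-handed substrate ⇌ catalyst intermediate A (K = 2.30 M⁻¹, k = 0.0240 M⁻¹ s⁻¹)

At 25.0 h this flask holds 29.5 % of product, less than the ceiling of 30.0 %, with partner down to 0.00913 M, and the remainder of the 31.0 % is substrate bound in the two catalyst intermediates, 1.43 %.

For the neighbour flask with 1.5 M of solid reagent, the same division gives a ceiling of 75.0 %, but at 25.0 h that flask has 57.4 % reacted, with 0.365 M of partner still in solution, left-handed substrate down to 0.680 % and a product excess of 73.6 %.

The readings stem from a simulated flask from invented constants; the scatter is artificial.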